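Numbering used throughout: ring A is C1–C6 (C1 OMe, C3 oxygen, C5 bridge), ring B is B1–B6 (B1 bridge, B3 oxygen, B6 benzyl group), and the four outer hydroxyphenyl rings on C2, C4, C6 and B6 are rings C, D, E and F.

Assumption: 3-hydroxy-5-methoxybenzaldehyde (1), 1-(benzyloxy)-3-(bromomethyl)benzene (3) and the THF solution of [2-(1,3-dioxolan-2-yl)ethyl]zinc bromide (9) are taken as catalogue chemicals.

## Analysis of the target

Bleochrin B (17) is an achiral bibenzyl with six benzene rings and no other ring. Ring A is hexasubstituted: OMe at C1, OH at C3, 4-hydroxybenzyl groups at C2, C4 and C6, and at C5 the CH2CH2 bridge to B1. Ring B carries OH at B3 and the fourth 4-hydroxybenzyl group at B6, ortho to the bridge and para to the B3 oxygen. There is no stereocentre, so the problem is regiochemistry and congestion, not configuration. The sensitive groups are the five electron-rich free phenols, the four doubly benzylic CH2 groups, and the O1 methyl ether, which must stay distinct from the O3 hydroxyl although both oxygens sit between two benzyl groups. The hard part is ring A, where every position is occupied and three identical carbon substituents each lie between two ortho neighbours. The plan rests on the fourfold repeat: rings C, D, E and F are identical para-substituted phenols, and a 4-alkylphenol is the dehydrogenation product of a 4-alkylcyclohex-2-enone, which is the Robinson annulation product of an aldehyde RCH2CHO and methyl vinyl ketone (12). In addition, C2, C4 and C6 are the three carbons of ring A activated by both ether oxygens and B6 is the carbon of ring B para to its oxygen, so all four are sites at which a handle can be introduced by electrophilic substitution.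

## Retrosynthetic reasoning

17 from 16. The last disconnection is the O–CH2Ph bond at O3 and at O3 of ring B. Benzyl was chosen because it survives base, mild acid, organozinc reagents and oxidative palladium chemistry, and because its removal by hydrogenolysis leaves the methyl ether at O1 untouched. The phenols of rings C to F need no protection, since they appear only one step earlier.

16 from 15. Rings C to F are taken back from phenols to 4-substituted cyclohex-2-enones by adding back eight hydrogen atoms. No bond of the skeleton is cut, but four arenes become aliphatic rings that carbonyl chemistry can build. The forward reaction, a catalytic aerobic dehydrogenation, must aromatize four enones without attacking the diarylmethane CH2 groups or the benzyl ethers. It also erases the four stereocentres of 15.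

15 from 11 and 12. In each enone ring two bonds are cut: the C=C bond (aldol condensation) and the bond between the ring carbon bearing the benzylic CH2 and its saturated ring neighbour (Michael addition). This is the only cut that turns all four rings into the same simple unit, a 3-oxopropyl arm on the core plus one molecule of 12 per ring, so four rings and eight C–C bonds come from one operation. It also places the ketone opposite the substituted carbon, which is the para relationship the target needs. The forward reaction passes through the keto-aldehyde 13 and the aldol 14.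

11 from 10, and 10 from 8 and 9. The aldehydes are masked as dioxolanes so that the carbon–carbon bond formation can be done with an organometallic reagent. The four aryl–CH2 bonds at C2, C4, C6 and B6 are then cut, giving the tetrabromide 8 and four molecules of the three-carbon zinc reagent 9. These bonds are chosen because their aryl carbons are the ones a halogen can reach selectively. The forward Negishi coupling has to work at three di-ortho-substituted positions and one mono-ortho-substituted position.

8 from 7. Four C–Br bonds are cut. On ring A all three free positions are activated by both oxygens; on ring B the position para to the ether oxygen is B6. The forward bromination must put three bromines on ring A and exactly one on ring B.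

7 from 6, and 6 from 5 and 2. The central CH2–CH2 bond is traced back to an alkene and cut by a Wittig disconnection into the ring A aldehyde 2 and the ring B ylide 5, generated from the phosphonium salt 4. Alkene geometry is irrelevant because the double bond is saturated by a metal-free reduction that spares the benzyl ethers.

2 from 1, and 4 from 3. O-Benzylation of 1 fixes the O1/O3 distinction of ring A at the first step, since 1 already carries one methyl ether and one free hydroxyl. Salt 4 comes from the benzylic bromide 3 by quaternisation.

## Alternatives that were turned down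

Alternative 1: Ring A is opened at C4–C5 to the open-chain styryl triketone A2, (E)-1-{5-(benzyloxy)-2-[4-(benzyloxy)benzyl]phenyl}-4,6-bis[4-(benzyloxy)benzyl]-9-[4-(benzyloxy)phenyl]non-1-ene-3,5,7-trione. In the forward direction base would close A2 by aldol condensation of its C8 methylene onto the C3 styryl ketone, and enolisation would give the resorcinol stilbene A1, 2,4,6-tris[4-(benzyloxy)benzyl]-5-{(E)-2-[5-(benzyloxy)-2-(4-(benzyloxy)benzyl)phenyl]ethenyl}benzene-1,3-diol.
- For: the fully substituted ring is made in one biomimetic closure with all three benzyl groups and the bridge in place, no cross-coupling at a hindered arene is needed, and one final hydrogenation would saturate the stilbene and remove every benzyl ether. On convergence and on avoiding hindered couplings it is stronger than the chosen route.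
- Against: A2 is a thrice C-alkylated polyketone. Its assembly needs regiocontrolled alkylation or acylation of polycarbonyl anions, it exists as a mixture of tautomers, and it has competing closures (O-attack to pyranones, conjugate addition of an enol oxygen to the styryl enone).
- Decisive point: A1 has two free hydroxyls at C1 and C3 in nearly identical surroundings, each flanked by two 4-(benzyloxy)benzyl groups, so methylation of O1 alone cannot be expected to be selective.
- Comparison: the chosen route carries the O1/O3 distinction from compound 1 and uses only individually precedented steps.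

Alternative 2: Ring A is cut at C4–C5 and C1–C6 into the cyclohexadiene A4, 2,4-bis[4-(benzyloxy)benzyl]-1-methoxy-3-[(trimethylsilyl)oxy]cyclohexa-1,3-diene, and the aryl ynone A5, 1-[4-(benzyloxy)phenyl]-5-{5-(benzyloxy)-2-[4-(benzyloxy)benzyl]phenyl}pent-2-yn-1-one. In the forward direction a [4+2] cycloaddition is followed by thermal cycloreversion that expels the saturated two-carbon bridge (Alder–Rickert reaction), giving the ring A aryl ketone A3 with C1 OMe, C3 OSiMe3 and a 4-(benzyloxy)benzoyl group at C6.
- For: the regiochemistry is electronically matched, since the donor-activated terminus C4 attacks the β-carbon of A5. The O1 methyl / O3 silyl distinction arises automatically, so on oxygen differentiation it is as good as the chosen route.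
- Against: both diene termini are fully substituted and the dienophile is an internal alkyne, so two quaternary bridgeheads must form at the high temperatures the cycloreversion needs, where a silyl dienol ether can isomerise or desilylate. A4 itself needs regiodefined O-methylation and silylation of an unsymmetrical cyclic 1,3-dicarbonyl precursor. A3 still carries a diaryl ketone at the C6 benzylic carbon that must be reduced.
- Comparison: every one of the four hydroxybenzyl units has to be made and attached separately, so the step count is higher. The chosen route makes all four from one arm type and 12.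

Alternative 3: Ring B is cut at B1–B2 and B5–B6 into 1-methoxy-3-(trimethylsilyloxy)buta-1,3-diene A8 and the ring A ynone A7, 1-[4-(benzyloxy)phenyl]-5-{3-(benzyloxy)-2,4,6-tris[4-(benzyloxy)benzyl]-5-methoxyphenyl}pent-2-yn-1-one. In the forward direction cycloaddition, loss of the methoxy group and loss of the silyl group give ring B as the 4-acylphenol A6.
- For: this cycloaddition of an oxygenated diene to an alkynyl ketone is well precedented, mild and regiochemically secure (oxygen ends para to the acyl carbon, B3 para to B6). As a single key step it is more reliable than a fourfold annulation.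
- Against: it builds the easy ring. Ring B is only trisubstituted, and the whole difficulty of hexasubstituted ring A is moved into the preparation of A7, which needs the same hindered aryl–alkyl couplings as the chosen route plus a pentynone chain. A6 also has a ketone at the B6 benzylic carbon to remove.
- Comparison: the chosen route uses comparable ring A functionalisation (halogenation and coupling of 7 to 8 and 10) but draws all four hydroxyphenyl rings from it in one step, with no ketone to delete afterwards.

Key step: step 8

## Route

Step 1
Reactants: 1 3-hydroxy-5-methoxybenzaldehyde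
Product: 2 3-(benzyloxy)-5-methoxybenzaldehyde
Conditions: BnBr, K2CO3, DMF, rt
Reagents that add atoms: benzyl bromide, BrCc1ccccc1
Why: Williamson ether synthesis; the phenoxide of 1 displaces bromide from the benzylic halide, the aldehyde is inert to K2CO3, and the O1 methyl / O3 benzyl distinction of ring A is fixed here.

Step 2
Reactants: 3 1-(benzyloxy)-3-(bromomethyl)benzene
Product: 4 {[3-(benzyloxy)phenyl]methyl}triphenylphosphonium bromide
Conditions: PPh3, toluene, reflux
Reagents that add atoms: triphenylphosphine, c1ccc(cc1)P(c1ccccc1)c1ccccc1
Why: SN2 quaternisation of a primary benzylic bromide by the phosphine; the salt should precipitate from toluene, which drives the reaction and purifies the product.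

Step 3
Reactants: 4 {[3-(benzyloxy)phenyl]methyl}triphenylphosphonium bromide; 2 3-(benzyloxy)-5-methoxybenzaldehyde
Product: 6 1-(benzyloxy)-3-{2-[3-(benzyloxy)phenyl]ethenyl}-5-methoxybenzene (E/Z mixture), via phosphonium ylide 5 (not isolated)
Conditions: KOtBu, THF, 0 °C; then 2, 0 °C to rt
Reagents that add atoms: none
Why: Wittig olefination; deprotonation gives the semi-stabilised benzylic ylide 5, which adds to the aryl aldehyde and collapses through the oxaphosphetane. An E/Z mixture is expected and is harmless because the alkene is saturated in the next step.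

Step 4
Reactants: 6 1-(benzyloxy)-3-{2-[3-(benzyloxy)phenyl]ethenyl}-5-methoxybenzene (E/Z mixture)
Product: 7 1-(benzyloxy)-3-{2-[3-(benzyloxy)phenyl]ethyl}-5-methoxybenzene
Conditions: TsNHNH2 (excess, in portions), NaOAc, DME/H2O, reflux
Reagents that add atoms: none
Why: Diimide reduction; diimide released from the sulfonyl hydrazide transfers two hydrogens to the unpolarised C=C through a cyclic six-centre transition state. It leaves aryl benzyl ethers alone, which hydrogenation over palladium would cleave.

Step 5
Reactants: 7 1-(benzyloxy)-3-{2-[3-(benzyloxy)phenyl]ethyl}-5-methoxybenzene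
Product: 8 1-(benzyloxy)-2,4,6-tribromo-3-{2-[5-(benzyloxy)-2-bromophenyl]ethyl}-5-methoxybenzene (the C2/C4/C6/B6-tetrabromide of 7)
Conditions: NBS (4.2 equiv), MeCN/CH2Cl2, 0 °C to rt, dark
Reagents that add atoms: N-bromosuccinimide (four equivalents), O=C1CCC(=O)N1Br.O=C1CCC(=O)N1Br.O=C1CCC(=O)N1Br.O=C1CCC(=O)N1Br
Why: Fourfold electrophilic aromatic bromination, one molecule of the reagent per new C–Br bond; on ring A each of C2, C4 and C6 is ortho or para to both oxygens and all three are filled, while on ring B the position para to the ether oxygen (B6) is the preferred site of this reagent for 3-alkyl aryl ethers and the ring is then deactivated toward a second bromine. The polar medium, darkness and absence of acid should keep the benzylic CH2 groups and the benzyl ethers untouched.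

Step 6
Reactants: 8 C2/C4/C6/B6-tetrabromide of 7; 9 [2-(1,3-dioxolan-2-yl)ethyl]zinc bromide (4 equiv are incorporated)
Product: 10 C2/C4/C6/B6-tetrakis[2-(1,3-dioxolan-2-yl)ethyl] derivative of 7
Conditions: 9 (8 equiv), Pd(OAc)2 (10 mol %), 2-dicyclohexylphosphino-2',6'-dimethoxybiphenyl (20 mol %), THF, 60 °C
Reagents that add atoms: [2-(1,3-dioxolan-2-yl)ethyl]zinc bromide 9 (three further equivalents), Br[Zn]CCC1OCCO1.Br[Zn]CCC1OCCO1.Br[Zn]CCC1OCCO1
Why: Fourfold Negishi sp2–sp3 cross-coupling that consumes one molecule of 9 per C–Br bond; each C–Br bond adds oxidatively to zerovalent palladium, the primary alkyl group is transferred from zinc, and reductive elimination forms the aryl–CH2 bond, with the bulky electron-rich biarylphosphine speeding both palladium steps at di-ortho-substituted sites and suppressing β-hydride elimination. The three ring A sites are mutually meta, so the ortho environment of each is unchanged as the others react. A direct Heck reaction with allyl alcohol was set aside because its linear/branched and aldehyde/allylic-alcohol selectivities would have to hold four times on hindered bromides.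

Step 7
Reactants: 10 C2/C4/C6/B6-tetrakis[2-(1,3-dioxolan-2-yl)ethyl] derivative of 7
Product: 11 C2/C4/C6/B6-tetrakis(3-oxopropyl) derivative of 7 (tetra-aldehyde)
Conditions: 2 M HCl (aq), THF, 40 °C
Reagents that add atoms: water, O
Why: Acid-catalysed acetal hydrolysis through the oxocarbenium ion; aryl benzyl and methyl ethers are stable to dilute aqueous acid, and the tetra-aldehyde is used promptly to avoid autoxidation.

Step 8
Reactants: 11 C2/C4/C6/B6-tetrakis(3-oxopropyl) derivative of 7; 12 methyl vinyl ketone (but-3-en-2-one; 4 equiv are incorporated)
Product: 15 C2/C4/C6/B6-tetrakis[(4-oxocyclohex-2-en-1-yl)methyl] derivative of 7 (stereoisomer mixture), via tetrakis(2-formyl-5-oxohexyl) adduct 13 (not isolated), via tetra-aldol 14 (not isolated)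
Conditions: 12 (10 equiv), (S)-2-[methoxy(diphenyl)methyl]pyrrolidine (20 mol %), ethyl 3,4-dihydroxybenzoate (80 mol %), EtOAc, 4 °C to rt; evaporation of excess 12; then KOH (aq), Bu4NOH (cat.), THF/Et2O, rt to 40 °C
Reagents that add atoms: methyl vinyl ketone 12 (three further equivalents), CC(=O)C=C.CC(=O)C=C.CC(=O)C=C
Why: The secondary amine condenses with each CHO of 11 to an E-enamine whose nucleophilic carbon (the former aldehyde α-carbon) adds to the β-carbon of 12, which the catechol co-catalyst activates by hydrogen bonding; hydrolysis of the iminium returns the amine and leaves the 2-formyl-5-oxohexyl arm of 13. Hydroxide then generates the methyl-ketone enolate of each arm, which attacks its own aldehyde (14) and loses water by E1cB to give the conjugated enone 15, so that the four arms take up four molecules of 12 and eight C–C bonds form in all. The closest known reaction type is the amine-catalysed Michael addition of α-unbranched aldehydes to 12 followed by base-mediated aldol condensation to 4-substituted cyclohex-2-enones, an organocatalytic Robinson annulation; here it is run at four independent sites. Each of the four rings closes in the same mode, 6-(enolendo)-exo-trig, and no other ring size is open to 13, because the other enolate–carbonyl pairings within an arm would give four-membered rings. Each ring gains one stereocentre (its C4), set in the Michael step by the enamine face that the methoxydiphenylmethyl group of the catalyst leaves open; with one enantiomer of catalyst the four centres should be biased alike, but nothing depends on this since step 9 removes all four, and 15 is taken on as a stereoisomer mixture. The selectivity needed is chemoselectivity, conjugate addition ahead of aldehyde self-aldolisation and of a second alkylation: the bulky amine disfavours enamine attack on another aldehyde, the excess of 12 keeps the enamine trapped, and the alkylated α-carbon is tertiary and much slower to react again. The reacting α-carbons are separated from the congested arenes by a CH2 group, so the arms should behave like four separate 3-arylpropanals, and aldol reactions between different arms would need rings of eight or more members. Because the ketone carbon ends up opposite the carbon that carries the benzylic CH2, each ring is set up to give a phenol with OH para to that CH2.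

Step 9
Reactants: 15 C2/C4/C6/B6-tetrakis[(4-oxocyclohex-2-en-1-yl)methyl] derivative of 7 (stereoisomer mixture)
Product: 16 C2/C4/C6/B6-tetrakis(4-hydroxybenzyl) derivative of 7 (3,B3-di-O-benzyl bleochrin B)
Conditions: Pd(OCOCF3)2 (20 mol %), 2-(dimethylamino)pyridine (40 mol %), TsOH·H2O (80 mol %), O2 (1 atm), DMSO, 80 °C
Reagents that add atoms: none
Why: Aerobic dehydrogenation by divalent palladium, a known conversion of 4-substituted cyclohex-2-enones into phenols; each enone is palladated at the α'-carbon, β-hydride elimination introduces the second ring C=C bond, the ring tautomerises to the phenol, and O2 reoxidises the palladium hydride. The C4 stereocentres disappear, so the isomer mixture should converge on one compound; aryl ethers and diarylmethane CH2 groups are not activated under these conditions.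

Step 10
Reactants: 16 3,B3-di-O-benzyl bleochrin B
Product: 17 bleochrin B
Conditions: H2 (1 atm), 10 % Pd/C, EtOAc/MeOH, rt
Reagents that add atoms: none
Why: Hydrogenolysis of the two aryl benzyl ethers on palladium; the diarylmethane C–C bonds, the methyl ether and the arenes are inert at 1 atm and rt.

## Compound list

1 | 3-hydroxy-5-methoxybenzaldehyde | COc1cc(O)cc(C=O)c1 | starting material
2 | 3-(benzyloxy)-5-methoxybenzaldehyde | COc1cc(OCc2ccccc2)cc(C=O)c1 | intermediate
3 | 1-(benzyloxy)-3-(bromomethyl)benzene | BrCc1cccc(OCc2ccccc2)c1 | starting material
4 | {[3-(benzyloxy)phenyl]methyl}triphenylphosphonium bromide | [Br-].c1ccc(COc2cccc(C[P+](c3ccccc3)(c3ccccc3)c3ccccc3)c2)cc1 | intermediate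
5 | {[3-(benzyloxy)phenyl]methylidene}triphenylphosphorane (ylide) | c1ccc(COc2cccc(C=P(c3ccccc3)(c3ccccc3)c3ccccc3)c2)cc1 | intermediate (not isolated)
6 | 1-(benzyloxy)-3-{2-[3-(benzyloxy)phenyl]ethenyl}-5-methoxybenzene, E/Z mixture | COc1cc(OCc2ccccc2)cc(C=Cc2cccc(OCc3ccccc3)c2)c1 | intermediate
7 | 1-(benzyloxy)-3-{2-[3-(benzyloxy)phenyl]ethyl}-5-methoxybenzene | COc1cc(OCc2ccccc2)cc(CCc2cccc(OCc3ccccc3)c2)c1 | intermediate
8 | 1-(benzyloxy)-2,4,6-tribromo-3-{2-[5-(benzyloxy)-2-bromophenyl]ethyl}-5-methoxybenzene | COc1c(Br)c(OCc2ccccc2)c(Br)c(CCc2cc(OCc3ccccc3)ccc2Br)c1Br | intermediate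
9 | [2-(1,3-dioxolan-2-yl)ethyl]zinc bromide | Br[Zn]CCC1OCCO1 | starting material
10 | 7 bearing 2-(1,3-dioxolan-2-yl)ethyl groups at C2, C4, C6 and B6 | COc1c(CCC2OCCO2)c(OCc2ccccc2)c(CCC2OCCO2)c(CCc2cc(OCc3ccccc3)ccc2CCC2OCCO2)c1CCC1OCCO1 | intermediate
11 | 7 bearing 3-oxopropyl groups at C2, C4, C6 and B6 (tetra-aldehyde) | COc1c(CCC=O)c(OCc2ccccc2)c(CCC=O)c(CCc2cc(OCc3ccccc3)ccc2CCC=O)c1CCC=O | intermediate
12 | methyl vinyl ketone (but-3-en-2-one) | CC(=O)C=C | starting material
13 | 7 bearing 2-formyl-5-oxohexyl groups at C2, C4, C6 and B6, stereoisomer mixture | COc1c(CC(C=O)CCC(C)=O)c(OCc2ccccc2)c(CC(C=O)CCC(C)=O)c(CCc2cc(OCc3ccccc3)ccc2CC(C=O)CCC(C)=O)c1CC(C=O)CCC(C)=O | intermediate (not isolated)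
14 | 7 bearing (2-hydroxy-4-oxocyclohexyl)methyl groups at C2, C4, C6 and B6, stereoisomer mixture | COc1c(CC2CCC(=O)CC2O)c(OCc2ccccc2)c(CC2CCC(=O)CC2O)c(CCc2cc(OCc3ccccc3)ccc2CC2CCC(=O)CC2O)c1CC1CCC(=O)CC1O | intermediate (not isolated)
15 | 7 bearing (4-oxocyclohex-2-en-1-yl)methyl groups at C2, C4, C6 and B6, stereoisomer mixture | COc1c(CC2C=CC(=O)CC2)c(OCc2ccccc2)c(CC2C=CC(=O)CC2)c(CCc2cc(OCc3ccccc3)ccc2CC2C=CC(=O)CC2)c1CC1C=CC(=O)CC1 | intermediate
16 | 3,B3-di-O-benzyl bleochrin B (7 bearing 4-hydroxybenzyl groups at C2, C4, C6 and B6) | COc1c(Cc2ccc(O)cc2)c(OCc2ccccc2)c(Cc2ccc(O)cc2)c(CCc2cc(OCc3ccccc3)ccc2Cc2ccc(O)cc2)c1Cc1ccc(O)cc1 | intermediate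
17 | bleochrin B | COc1c(Cc2ccc(O)cc2)c(O)c(Cc2ccc(O)cc2)c(CCc2cc(O)ccc2Cc2ccc(O)cc2)c1Cc1ccc(O)cc1 | target

## Step count and risk

Total: 10 steps. Longest linear sequence: 9 steps (steps 1 and 3 to 10; the branch through step 2 is equally long).

Step 8 (key step). The most likely failure is uneven conversion across the four arms, together with aldehyde self-condensation or oligomerisation of 12 during the long reaction time a fourfold process needs, giving an inseparable mixture of partly annulated material. Fallback, from 11 back to 15: the aldehydes are converted stoichiometrically into the tetrakis(pyrrolidine enamine) F1 (excess pyrrolidine, K2CO3, toluene, 0 °C to rt, volatiles removed). F1 is treated with 12 in dioxane and then heated with aqueous AcOH/NaOAc, which hydrolyses the iminium ions, closes the rings and dehydrates to 15. This is the classical Stork enamine form of the Robinson annulation; no free aldehyde is present while the Michael acceptor is consumed.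

Step 6. Oxidative addition at the di-ortho-substituted, electron-rich C–Br bonds may be slow, so that protodebromination or β-hydride elimination of the alkylpalladium intermediate competes and leaves arms missing. Fallback, from 8 back to 11: fourfold Stille allylation (allyltributylstannane, Pd(PPh3)4, toluene, 110 °C) gives the tetraallyl compound F2. The allyl group is the smallest sp3 partner and cannot undergo β-hydride loss on palladium. Hydroboration with 9-borabicyclo[3.3.1]nonane and oxidation with H2O2/NaOH gives the tetrakis(3-hydroxypropyl) compound F3, and Dess–Martin oxidation gives 11, bypassing 10.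

Step 9. Aromatization may stall after some of the rings, because the phenols formed can bind and slow the catalyst, or oxidation may spread to the doubly benzylic CH2 groups at 80 °C under O2. Fallback, from 15 back to 16: kinetic α'-deprotonation and silylation (LiN(iPr)2, Me3SiCl, THF, −78 °C) gives the tetrakis(trimethylsilyl dienol ether) F4. Saegusa–Ito oxidation with Pd(OAc)2 in MeCN at rt then introduces the second C=C bond of each ring, and each ring should aromatise at once to the phenol of 16, without heating under oxygen.

Step 5. The third bromination of ring A, at the position between the two ether oxygens, may lag behind, and forcing it may start a second bromination of ring B or radical bromination at a benzylic CH2. Fallback, from 7 back to 10: the halogens are introduced in two rounds. Three equivalents of NBS at 0 °C should give the tribromide F5 (bromine at C4, C6 and B6). Negishi coupling with 9 as in step 6 then gives the tris(dioxolane) F6, whose ring A is now pentasubstituted and strongly activated at C2. One equivalent of NBS gives the C2 bromide F7, and a second Negishi coupling with 9 gives 10.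

## Further compounds

F1 | step 8 | 7 bearing (E)-3-(pyrrolidin-1-yl)prop-2-en-1-yl groups at C2, C4, C6 and B6 (tetrakis enamine) | COc1c(C/C=C/N2CCCC2)c(OCc2ccccc2)c(C/C=C/N2CCCC2)c(CCc2cc(OCc3ccccc3)ccc2C/C=C/N2CCCC2)c1C/C=C/N1CCCC1
F2 | step 6 | 7 bearing prop-2-en-1-yl groups at C2, C4, C6 and B6 | COc1c(CC=C)c(OCc2ccccc2)c(CC=C)c(CCc2cc(OCc3ccccc3)ccc2CC=C)c1CC=C
F3 | step 6 | 7 bearing 3-hydroxypropyl groups at C2, C4, C6 and B6 | COc1c(CCCO)c(OCc2ccccc2)c(CCCO)c(CCc2cc(OCc3ccccc3)ccc2CCCO)c1CCCO
F4 | step 9 | 7 bearing {4-[(trimethylsilyl)oxy]cyclohexa-2,4-dien-1-yl}methyl groups at C2, C4, C6 and B6, stereoisomer mixture | COc1c(CC2C=CC(O[Si](C)(C)C)=CC2)c(OCc2ccccc2)c(CC2C=CC(O[Si](C)(C)C)=CC2)c(CCc2cc(OCc3ccccc3)ccc2CC2C=CC(O[Si](C)(C)C)=CC2)c1CC1C=CC(O[Si](C)(C)C)=CC1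
F5 | step 5 | 1-(benzyloxy)-2,4-dibromo-3-{2-[5-(benzyloxy)-2-bromophenyl]ethyl}-5-methoxybenzene (bromine at C4, C6 and B6) | COc1cc(OCc2ccccc2)c(Br)c(CCc2cc(OCc3ccccc3)ccc2Br)c1Br
F6 | step 5 | 7 bearing 2-(1,3-dioxolan-2-yl)ethyl groups at C4, C6 and B6 | COc1cc(OCc2ccccc2)c(CCC2OCCO2)c(CCc2cc(OCc3ccccc3)ccc2CCC2OCCO2)c1CCC1OCCO1
F7 | step 5 | C2 bromide of the tris(dioxolane) F6 | COc1c(Br)c(OCc2ccccc2)c(CCC2OCCO2)c(CCc2cc(OCc3ccccc3)ccc2CCC2OCCO2)c1CCC1OCCO1
A1 | alternative 1 | 2,4,6-tris[4-(benzyloxy)benzyl]-5-{(E)-2-[5-(benzyloxy)-2-(4-(benzyloxy)benzyl)phenyl]ethenyl}benzene-1,3-diol | Oc1c(Cc2ccc(OCc3ccccc3)cc2)c(O)c(Cc2ccc(OCc3ccccc3)cc2)c(/C=C/c2cc(OCc3ccccc3)ccc2Cc2ccc(OCc3ccccc3)cc2)c1Cc1ccc(OCc2ccccc2)cc1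
A2 | alternative 1 | (E)-1-{5-(benzyloxy)-2-[4-(benzyloxy)benzyl]phenyl}-4,6-bis[4-(benzyloxy)benzyl]-9-[4-(benzyloxy)phenyl]non-1-ene-3,5,7-trione, mixture of stereoisomers and tautomers | O=C(CCc1ccc(OCc2ccccc2)cc1)C(Cc1ccc(OCc2ccccc2)cc1)C(=O)C(Cc1ccc(OCc2ccccc2)cc1)C(=O)/C=C/c1cc(OCc2ccccc2)ccc1Cc1ccc(OCc2ccccc2)cc1
A3 | alternative 2 | [4-(benzyloxy)phenyl]{3,5-bis[4-(benzyloxy)benzyl]-2-(2-{5-(benzyloxy)-2-[4-(benzyloxy)benzyl]phenyl}ethyl)-6-methoxy-4-[(trimethylsilyl)oxy]phenyl}methanone | COc1c(Cc2ccc(OCc3ccccc3)cc2)c(O[Si](C)(C)C)c(Cc2ccc(OCc3ccccc3)cc2)c(CCc2cc(OCc3ccccc3)ccc2Cc2ccc(OCc3ccccc3)cc2)c1C(=O)c1ccc(OCc2ccccc2)cc1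
A4 | alternative 2 | 2,4-bis[4-(benzyloxy)benzyl]-1-methoxy-3-[(trimethylsilyl)oxy]cyclohexa-1,3-diene | COC1=C(Cc2ccc(OCc3ccccc3)cc2)C(O[Si](C)(C)C)=C(Cc2ccc(OCc3ccccc3)cc2)CC1
A5 | alternative 2 | 1-[4-(benzyloxy)phenyl]-5-{5-(benzyloxy)-2-[4-(benzyloxy)benzyl]phenyl}pent-2-yn-1-one | O=C(C#CCCc1cc(OCc2ccccc2)ccc1Cc1ccc(OCc2ccccc2)cc1)c1ccc(OCc2ccccc2)cc1
A6 | alternative 3 | [4-(benzyloxy)phenyl][2-(2-{3-(benzyloxy)-2,4,6-tris[4-(benzyloxy)benzyl]-5-methoxyphenyl}ethyl)-4-hydroxyphenyl]methanone | COc1c(Cc2ccc(OCc3ccccc3)cc2)c(OCc2ccccc2)c(Cc2ccc(OCc3ccccc3)cc2)c(CCc2cc(O)ccc2C(=O)c2ccc(OCc3ccccc3)cc2)c1Cc1ccc(OCc2ccccc2)cc1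
A7 | alternative 3 | 1-[4-(benzyloxy)phenyl]-5-{3-(benzyloxy)-2,4,6-tris[4-(benzyloxy)benzyl]-5-methoxyphenyl}pent-2-yn-1-one | COc1c(Cc2ccc(OCc3ccccc3)cc2)c(OCc2ccccc2)c(Cc2ccc(OCc3ccccc3)cc2)c(CCC#CC(=O)c2ccc(OCc3ccccc3)cc2)c1Cc1ccc(OCc2ccccc2)cc1
A8 | alternative 3 | (E)-1-methoxy-3-[(trimethylsilyl)oxy]buta-1,3-diene | CO/C=C/C(=C)O[Si](C)(C)C
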